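The route rests on cutting two neighbouring bonds of ring B at once: C6–pentyl and C1–CO2H. The feature exploited is that carboxyl-bearing C1 and pentyl-bearing C6 are adjacent, with C1 also ortho to the C2 methoxy group, which biases addition to an aryne spanning C1 and C6. In one flask, the TIPS ether of 3-fluoro-5-methoxyphenol is lithiated between fluorine and methoxy, loses LiF, adds pentyllithium at C6 and is carboxylated at C1, giving the fully substituted ring B acid. The depside ester to ring A is then made by routine acylation with a benzyl-protected heptyl acid, and one hydrogenolysis releases the target.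

Key step: step 3

Remark: ring B is numbered from its carboxyl carbon (C1 carboxyl, C2 methoxy, C4 ester oxygen, C6 pentyl), ring A is the heptyl-bearing ring, and pentyllithium is made and titrated as a stock solution, which is counted as a step.

Step 1
Reactants: 1 3-fluoro-5-methoxyphenol
Product: 2 (3-fluoro-5-methoxyphenoxy)triisopropylsilane
Conditions: TIPSCl, imidazole, DMF, rt
Reagents that add atoms: triisopropylsilyl chloride, CC(C)[Si](Cl)(C(C)C)C(C)C
Why: Imidazole-promoted O-silylation of a phenol is routine, and the bulky TIPS ether is chosen because it withstands alkyllithiums and screens both of its ortho positions from metalation.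

Step 2
Reactants: 3 1-bromopentane
Product: 4 pentyllithium
Conditions: Li (2.2 equiv, 1% Na), Et2O, −10 °C; filtered and titrated
Reagents that add atoms: lithium, [Li]
Why: Reductive lithiation of a primary alkyl bromide by lithium metal in cold ether is the classical alkyllithium preparation and should proceed with little Wurtz coupling at this temperature.

Step 3
Reactants: 2 (3-fluoro-5-methoxyphenoxy)triisopropylsilane; 4 pentyllithium
Product: 9 2-methoxy-6-pentyl-4-(triisopropylsilyloxy)benzoic acid, via ortho-lithiated fluoroarene 5 (not isolated), via 3-methoxy-5-(triisopropylsilyloxy)benzyne 6 (not isolated), via pentylated aryllithium 7 (not isolated), via lithium carboxylate 8 (not isolated)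
Conditions: 4 (3 equiv), THF, −78 °C, then −78 → 0 °C; CO2 (g), −78 °C; 1 M HCl, 0 °C
Reagents that add atoms: carbon dioxide, O=C=O
Why: The first equivalent of 4 removes the ring proton flanked by fluorine and methoxy (directed ortho-metalation at the most acidic, doubly activated site) to give 5, which on warming expels LiF to give aryne 6; a second equivalent of 4 adds to the former C–F carbon (C6), and the aryllithium 7, now on the former C–H carbon (C1), is carboxylated to 8 and protonated on work-up. The closest known reaction type is the generation of 3-alkoxybenzynes from ortho-lithiated fluoroanisoles in the presence of excess alkyllithium, with electrophilic quench of the 2-alkoxyaryllithium so formed. No ring is closed and no stereocentre is created. Site selectivity of lithiation is required and is secured by the bulky, weakly coordinating TIPS ether, which shields both of its ortho positions and leaves only the carbon between fluorine and methoxy. Regioselectivity of addition to 6 is required and is secured by the methoxy group next to the triple bond, whose inductive pull distorts the aryne and stabilises (and chelates) lithium on the adjacent carbon, so the nucleophile enters at the remote terminus. Complete metalation at −78 °C before warming and an excess of 4 should keep 6 from being captured by aryllithiums or by unmetalated 2.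

Step 4
Reactants: 9 2-methoxy-6-pentyl-4-(triisopropylsilyloxy)benzoic acid
Product: 10 benzyl 2-methoxy-6-pentyl-4-(triisopropylsilyloxy)benzoate
Conditions: BnBr, KHCO3, DMF, rt
Reagents that add atoms: benzyl bromide, BrCc1ccccc1
Why: Carboxylate O-alkylation (SN2 on benzyl bromide) is indifferent to the crowding around the carbonyl carbon, and the weak base KHCO3 should leave the aryl silyl ether intact; benzyl hexanoate arising from excess 4 is removed here by chromatography.

Step 5
Reactants: 10 benzyl 2-methoxy-6-pentyl-4-(triisopropylsilyloxy)benzoate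
Product: 11 benzyl 4-hydroxy-2-methoxy-6-pentylbenzoate
Conditions: Bu4NF, AcOH, THF, 0 °C
Reagents that add atoms: none
Why: Fluoride-induced desilylation, driven by Si–F bond formation and buffered with acetic acid, should free the C4 phenol while the benzyl ester and the methyl ether stay untouched.

Step 6
Reactants: 12 methyl orsellinate (methyl 2,4-dihydroxy-6-methylbenzoate)
Product: 13 methyl 2-hydroxy-4-methoxy-6-methylbenzoate
Conditions: MeI (1.1 equiv), K2CO3, acetone, rt
Reagents that add atoms: iodomethane, CI
Why: Williamson etherification should be selective for the 4-hydroxyl because the 2-hydroxyl is locked in a hydrogen bond to the ester carbonyl and is less acidic and less nucleophilic.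

Step 7
Reactants: 13 methyl 2-hydroxy-4-methoxy-6-methylbenzoate
Product: 14 methyl 2-(benzyloxy)-4-methoxy-6-methylbenzoate
Conditions: BnBr, K2CO3, DMF, 60 °C
Reagents that add atoms: benzyl bromide, BrCc1ccccc1
Why: Williamson benzylation under more forcing conditions alkylates the remaining hydrogen-bonded phenol and installs a group that the final hydrogenolysis removes.

Step 8
Reactants: 14 methyl 2-(benzyloxy)-4-methoxy-6-methylbenzoate
Product: 16 methyl 2-(benzyloxy)-6-heptyl-4-methoxybenzoate, via benzylic lithium species 15 (not isolated)
Conditions: LiN(iPr)2 (LDA), THF, −78 °C; 1-iodohexane, DMPU, −78 → −20 °C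
Reagents that add atoms: 1-iodohexane, CCCCCCI
Why: Lateral lithiation of an ortho-toluate gives the ester-stabilised benzylic anion 15, which should undergo SN2 alkylation with the primary iodide, the flanking ortho substituents shielding the ester carbonyl from self-condensation.

Step 9
Reactants: 16 methyl 2-(benzyloxy)-6-heptyl-4-methoxybenzoate
Product: 18 2-(benzyloxy)-6-heptyl-4-methoxybenzoic acid, via potassium carboxylate 17 (not isolated)
Conditions: KOH, DMSO/H2O, 90 °C; then 1 M HCl, 0 °C
Reagents that add atoms: potassium hydroxide, [K+].[OH-]
Why: Saponification of a hindered 2,6-disubstituted methyl benzoate is feasible with poorly solvated hydroxide in aqueous DMSO, and cold acidification of 17 should avoid protodecarboxylation of the electron-rich acid.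

Step 10
Reactants: 18 2-(benzyloxy)-6-heptyl-4-methoxybenzoic acid; 11 benzyl 4-hydroxy-2-methoxy-6-pentylbenzoate
Product: 20 benzyl 4-{[2-(benzyloxy)-6-heptyl-4-methoxybenzoyl]oxy}-2-methoxy-6-pentylbenzoate, via mixed trifluoroacetic anhydride 19 (not isolated)
Conditions: (CF3CO)2O, toluene, 0 °C → rt
Reagents that add atoms: none
Why: Trifluoroacetic anhydride converts the electron-rich acid into mixed anhydride 19, an acylium-like donor that should O-acylate the unhindered phenol of 11 in the classical depside esterification, ring B being deactivated towards C-acylation by its ester group.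

Step 11
Reactants: 20 benzyl 4-{[2-(benzyloxy)-6-heptyl-4-methoxybenzoyl]oxy}-2-methoxy-6-pentylbenzoate
Product: 21 4-[(2-heptyl-6-hydroxy-4-methoxybenzoyl)oxy]-2-methoxy-6-pentylbenzoic acid
Conditions: H2 (1 atm), 10% Pd/C, EtOAc, rt
Reagents that add atoms: none
Why: Heterogeneous hydrogenolysis should cleave both benzylic C–O bonds (benzyl ester and benzyl ether) while the aryl ester link, the methyl ethers and the alkyl chains are inert.

Compound list
1 | 3-fluoro-5-methoxyphenol | COc1cc(O)cc(F)c1 | starting material
2 | (3-fluoro-5-methoxyphenoxy)triisopropylsilane | COc1cc(F)cc(O[Si](C(C)C)(C(C)C)C(C)C)c1 | intermediate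
3 | 1-bromopentane | CCCCCBr | starting material
4 | pentyllithium | [Li]CCCCC | intermediate
5 | [2-fluoro-6-methoxy-4-(triisopropylsilyloxy)phenyl]lithium | COc1cc(O[Si](C(C)C)(C(C)C)C(C)C)cc(F)c1[Li] | intermediate
6 | 3-methoxy-5-(triisopropylsilyloxy)benzyne | COC1=CC(O[Si](C(C)C)(C(C)C)C(C)C)=CC#C1 | intermediate
7 | [2-methoxy-6-pentyl-4-(triisopropylsilyloxy)phenyl]lithium | CCCCCc1cc(O[Si](C(C)C)(C(C)C)C(C)C)cc(OC)c1[Li] | intermediate
8 | lithium 2-methoxy-6-pentyl-4-(triisopropylsilyloxy)benzoate | CCCCCc1cc(O[Si](C(C)C)(C(C)C)C(C)C)cc(OC)c1C(=O)[O-].[Li+] | intermediate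
9 | 2-methoxy-6-pentyl-4-(triisopropylsilyloxy)benzoic acid | CCCCCc1cc(O[Si](C(C)C)(C(C)C)C(C)C)cc(OC)c1C(=O)O | intermediate
10 | benzyl 2-methoxy-6-pentyl-4-(triisopropylsilyloxy)benzoate | CCCCCc1cc(O[Si](C(C)C)(C(C)C)C(C)C)cc(OC)c1C(=O)OCc1ccccc1 | intermediate
11 | benzyl 4-hydroxy-2-methoxy-6-pentylbenzoate | CCCCCc1cc(O)cc(OC)c1C(=O)OCc1ccccc1 | intermediate
12 | methyl orsellinate (methyl 2,4-dihydroxy-6-methylbenzoate) | COC(=O)c1c(C)cc(O)cc1O | starting material
13 | methyl 2-hydroxy-4-methoxy-6-methylbenzoate | COC(=O)c1c(C)cc(OC)cc1O | intermediate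
14 | methyl 2-(benzyloxy)-4-methoxy-6-methylbenzoate | COC(=O)c1c(C)cc(OC)cc1OCc1ccccc1 | intermediate
15 | [3-(benzyloxy)-5-methoxy-2-(methoxycarbonyl)benzyl]lithium | COC(=O)c1c(C[Li])cc(OC)cc1OCc1ccccc1 | intermediate
16 | methyl 2-(benzyloxy)-6-heptyl-4-methoxybenzoate | CCCCCCCc1cc(OC)cc(OCc2ccccc2)c1C(=O)OC | intermediate
17 | potassium 2-(benzyloxy)-6-heptyl-4-methoxybenzoate | CCCCCCCc1cc(OC)cc(OCc2ccccc2)c1C(=O)[O-].[K+] | intermediate
18 | 2-(benzyloxy)-6-heptyl-4-methoxybenzoic acid | CCCCCCCc1cc(OC)cc(OCc2ccccc2)c1C(=O)O | intermediate
19 | 2-(benzyloxy)-6-heptyl-4-methoxybenzoic trifluoroacetic anhydride | CCCCCCCc1cc(OC)cc(OCc2ccccc2)c1C(=O)OC(=O)C(F)(F)F | intermediate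
20 | benzyl 4-{[2-(benzyloxy)-6-heptyl-4-methoxybenzoyl]oxy}-2-methoxy-6-pentylbenzoate | CCCCCCCc1cc(OC)cc(OCc2ccccc2)c1C(=O)Oc1cc(CCCCC)c(C(=O)OCc2ccccc2)c(OC)c1 | intermediate
21 | 4-[(2-heptyl-6-hydroxy-4-methoxybenzoyl)oxy]-2-methoxy-6-pentylbenzoic acid | CCCCCCCc1cc(OC)cc(O)c1C(=O)Oc1cc(CCCCC)c(C(=O)O)c(OC)c1 | target

Total step count: 11.
Longest linear sequence: 6 steps (steps 1, 3, 4, 5, 10, 11 from 3-fluoro-5-methoxyphenol; equally steps 6, 7, 8, 9, 10, 11 from methyl orsellinate).

Steps most likely to fail

Step 3. The aryne may be intercepted by an aryllithium instead of by pentyllithium, leading to biaryl and oligomer formation, or loss of LiF may be incomplete, so that carboxylation occurs without prior pentyl transfer. The fallback avoids the aryne and makes the same two bonds in the reverse order. It sets out from 2: metalation with 4 (1.1 equiv) in THF held at −78 °C gives 5, which is carboxylated cold to lithium 2-fluoro-6-methoxy-4-(triisopropylsilyloxy)benzoate F1 and acidified to 2-fluoro-6-methoxy-4-(triisopropylsilyloxy)benzoic acid F2. Treatment of F2 with excess 4 in THF (−78 °C → rt) regenerates F1, on which carboxylate-directed nucleophilic aromatic substitution (addition–elimination) displaces the ortho fluoride, the better leaving group compared with methoxide, to give 8. Acidic work-up returns the route at 9.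

Step 8. SN2 capture of the benzylic anion by an unactivated primary iodide may be slow, so that the anion is consumed by proton transfer or by addition to unreacted ester. The fallback sets out from 14: anion 15 is generated as before and alkylated with the far more reactive allylic electrophile (E)-1-bromohex-2-ene, giving methyl 2-(benzyloxy)-6-[(3E)-hept-3-en-1-yl]-4-methoxybenzoate F3. Homogeneous hydrogenation of the alkene with H2 and RhCl(PPh3)3 in benzene/ethanol, which leaves the benzyl ether alone, returns the route at 16.

Step 10. Under the acidic anhydride conditions, C-acylation of an electron-rich ring or acid-promoted loss of the ortho benzyl ether may compete with O-acylation. The fallback sets out from 18 and moves the acylation to basic conditions with an isolated acyl donor: oxalyl chloride with catalytic DMF in CH2Cl2 at 0 °C gives 2-(benzyloxy)-6-heptyl-4-methoxybenzoyl chloride F4. This is combined with phenol 11, triethylamine and catalytic DMAP in CH2Cl2, and the route is rejoined at 20.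

Further compounds
F1 | step 3 | lithium 2-fluoro-6-methoxy-4-(triisopropylsilyloxy)benzoate | COc1cc(O[Si](C(C)C)(C(C)C)C(C)C)cc(F)c1C(=O)[O-].[Li+]
F2 | step 3 | 2-fluoro-6-methoxy-4-(triisopropylsilyloxy)benzoic acid | COc1cc(O[Si](C(C)C)(C(C)C)C(C)C)cc(F)c1C(=O)O
F3 | step 8 | methyl 2-(benzyloxy)-6-[(3E)-hept-3-en-1-yl]-4-methoxybenzoate | CCC/C=C/CCc1cc(OC)cc(OCc2ccccc2)c1C(=O)OC
F4 | step 10 | 2-(benzyloxy)-6-heptyl-4-methoxybenzoyl chloride | CCCCCCCc1cc(OC)cc(OCc2ccccc2)c1C(=O)Cl
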